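**Plan**

- Numbering: tetralin C1–C4, C4a, C8a. Ring A is the fused arene (6-OMe, 7-OH), ring B the carbocycle, ring C the 4-hydroxy-3-methoxyphenyl group on C1.
- Cuts: C1–C2 (last bond of ring B), C2–C3 (malonate onto an allyl unit), C1–ring C (aryllithium onto the ring A aldehyde), C4–C4a (allyl transfer to the ring A bromide). The C3 vinyl group is a masked CH2OH.
- Enabling feature: C1 is benzylic to ring C, whose para-oxygen lets C1 be unmasked as the exocyclic carbon of a para-quinone methide. C2 sits four atoms away (C3, C4, C4a, C8a) on the ortho position of ring A and carries the future ester as a malonate.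
- Forward order: ring A bromo-aldehyde, allyl at C4a, ring C added at C1 and trapped as pivalate, chain lengthened by cross-metathesis, C3 and C2 installed by allylic alkylation, ring B closed at C1–C2, then ester trimmed, vinyl cut to CH2OH, benzyl groups removed.
- Stereochemistry: C3 from the iridium–phosphoramidite catalyst; C1 from C3 in a kinetically controlled chair-like closure (aryl cis to vinyl); C2 by base equilibration to the all-equatorial 1,2-trans-2,3-trans isomer.

Key step: step 7

Assumption: the (Sa,S,S) antipode of the BINOL-derived phosphoramidite L, O,O'-(1,1'-binaphthalene-2,2'-diyl) N,N-bis[1-(2-methoxyphenyl)ethyl]phosphoramidite, is taken to give the (R) centre of 13; the sense follows the ligand, so the mirror-image ligand is used if a test substrate shows the opposite sense.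

**Route**

Step 1
Reactants: 1 2-bromo-5-hydroxy-4-methoxybenzaldehyde
Product: 2 5-(benzyloxy)-2-bromo-4-methoxybenzaldehyde
Conditions: BnBr, K2CO3, DMF, rt
Reagents that add atoms: benzyl bromide, BrCc1ccccc1
Why: Williamson ether synthesis on the phenoxide, which protects the ring A oxygen (the future 7-OH) and leaves the aldehyde and aryl bromide untouched.

Step 2
Reactants: 2 5-(benzyloxy)-2-bromo-4-methoxybenzaldehyde; 3 allyltributylstannane
Product: 4 2-allyl-5-(benzyloxy)-4-methoxybenzaldehyde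
Conditions: Pd(PPh3)4 (5 mol%), toluene, 100 °C
Reagents that add atoms: none
Why: Stille coupling, in which the ortho-formyl group assists oxidative addition into the C–Br bond and the allyl group is transferred from tin to the carbon that becomes C4a.

Step 3
Reactants: 5 4-bromo-2-methoxyphenol
Product: 6 (4-bromo-2-methoxyphenoxy)triisopropylsilane
Conditions: TIPSCl, imidazole, DMF, rt
Reagents that add atoms: triisopropylsilyl chloride, CC(C)[Si](Cl)(C(C)C)C(C)C
Why: imidazole-promoted silylation of the phenol, the bulky silyl ether being chosen to survive organolithium and mildly basic conditions yet fall to fluoride in step 7.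

Step 4
Reactants: 6 (4-bromo-2-methoxyphenoxy)triisopropylsilane; 4 2-allyl-5-(benzyloxy)-4-methoxybenzaldehyde
Product: 9 racemic [2-allyl-5-(benzyloxy)-4-methoxyphenyl][3-methoxy-4-(triisopropylsilyloxy)phenyl]methyl pivalate, via aryllithium 7 (not isolated), via lithium alkoxide 8 (not isolated)
Conditions: n-BuLi, THF, −78 °C; then 4, −78 °C; then PivCl, −78 → 0 °C
Reagents that add atoms: pivaloyl chloride, CC(C)(C)C(Cl)=O
Why: bromine–lithium exchange followed by 1,2-addition of the aryllithium to the aldehyde forms the C1–ring C bond, and O-acylation of the lithium alkoxide installs the leaving group for step 7; the carbinol centre forms without control, which is harmless because it becomes trigonal in 15.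

Step 5
Reactants: 9 racemic pivalate from step 4; 10 allyl methyl carbonate
Product: 11 racemic (E)-4-{4-(benzyloxy)-5-methoxy-2-[(pivaloyloxy)(3-methoxy-4-(triisopropylsilyloxy)phenyl)methyl]phenyl}but-2-en-1-yl methyl carbonate
Conditions: second-generation Grubbs catalyst (5 mol%), 1,4-benzoquinone (10 mol%), 10 (4 equiv), CH2Cl2, 40 °C
Reagents that add atoms: none
Why: olefin cross-metathesis driven by loss of ethene should give the disubstituted alkene mainly as the E isomer, with benzoquinone suppressing migration of the benzylic double bond.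

Step 6
Reactants: 11 racemic E-allylic methyl carbonate; 12 dimethyl malonate
Product: 13 dimethyl 2-[(2R)-1-{4-(benzyloxy)-5-methoxy-2-[(pivaloyloxy)(3-methoxy-4-(triisopropylsilyloxy)phenyl)methyl]phenyl}but-3-en-2-yl]malonate as both epimers at the pivalate carbon
Conditions: [Ir(cod)Cl]2 (2 mol%), (Sa,S,S)-phosphoramidite L (4 mol%), TBD (8 mol%), THF, rt
Reagents that add atoms: none
Why: iridium-catalysed asymmetric allylic alkylation, in which the cyclometalated iridium–phosphoramidite complex ionises the carbonate, the released methoxide deprotonates the malonate, and attack at the substituted allyl terminus gives the branched product with the C3 configuration (R) set by the ligand antipode.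

Step 7
Reactants: 13 branched malonate from step 6
Product: 17 dimethyl (1R,3R)-7-(benzyloxy)-1-[4-(benzyloxy)-3-methoxyphenyl]-6-methoxy-3-vinyl-3,4-dihydronaphthalene-2,2(1H)-dicarboxylate, via tetrabutylammonium phenoxide 14 (not isolated), via para-quinone methide 15 (not isolated), via cyclised phenoxide 16 (not isolated)
Conditions: Bu4NF (2.5 equiv), THF (0.01 M), −40 → 0 °C; then BnBr (3 equiv), 0 °C → rt
Reagents that add atoms: benzyl bromide, BrCc1ccccc1
Why: Fluoride removes the silyl group from the ring C oxygen and phenoxide 14 expels pivalate by 1,6-elimination to give para-quinone methide 15, whose exocyclic carbon C1 is attacked by the fluoride-generated malonate carbanion at C2; the closest known reaction type is the 1,6-conjugate (vinylogous Michael) addition of malonates to para-quinone methides released in situ from para-silyloxy- or para-hydroxybenzyl precursors, here in intramolecular form. Ring B closes in a 6-exo-trig mode, C1 being the in-ring end of the exocyclic C1=C bond, and rearomatisation of ring C drives the addition. The new stereocentre C1 is controlled by C3 through a chair-like transition state in which the vinyl group is pseudo-equatorial (allylic 1,3-strain against the planar malonate) and the quinoid ring takes the pseudo-equatorial site to avoid a syn-axial contact with H3, so the aryl group should emerge cis to the vinyl group. The step needs this 1,3-cis facial selectivity under kinetic control and C-alkylation by the tethered malonate rather than intermolecular capture of 15; low temperature and high dilution serve both, the tether makes the six-membered closure the fastest path, and benzylation of phenoxide 16 in the same flask blocks retro-1,6-addition, which could otherwise drift C1 toward the pseudo-axial aryl isomer that the two C2 esters and H8 may favour. Both epimers of 13 at the pivalate carbon converge because that centre is trigonal in 15.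

Step 8
Reactants: 17 tetralin-2,2-diester from step 7
Product: 18 methyl (1R,3R)-7-(benzyloxy)-1-[4-(benzyloxy)-3-methoxyphenyl]-6-methoxy-3-vinyl-1,2,3,4-tetrahydronaphthalene-2-carboxylate as a mixture of C2 epimers
Conditions: LiCl, H2O, DMSO, 150 °C
Reagents that add atoms: none
Why: Krapcho dealkoxycarbonylation, in which chloride demethylates one ester by SN2 attack at its methyl group, the carboxylate loses CO2 and water protonates the enolate, leaving C1 and C3 unaffected.

Step 9
Reactants: 18 monoester as C2 epimers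
Product: 19 methyl (1R,2R,3R)-7-(benzyloxy)-1-[4-(benzyloxy)-3-methoxyphenyl]-6-methoxy-3-vinyl-1,2,3,4-tetrahydronaphthalene-2-carboxylate (ester trans to both neighbours)
Conditions: NaOMe, MeOH/THF, 50 °C
Reagents that add atoms: none
Why: base-mediated epimerisation through the ester enolate, C2 being the only enolisable centre, should funnel both epimers to the thermodynamic isomer in which aryl, ester and vinyl groups are all equatorial.

Step 10
Reactants: 19 all-trans vinyl ester
Product: 21 methyl (1R,2S,3S)-7-(benzyloxy)-1-[4-(benzyloxy)-3-methoxyphenyl]-3-(hydroxymethyl)-6-methoxy-1,2,3,4-tetrahydronaphthalene-2-carboxylate, via aldehyde 20 (not isolated)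
Conditions: OsO4 (2 mol%), NaIO4, 2,6-lutidine, dioxane/H2O, rt; then NaBH4, MeOH, 0 °C
Reagents that add atoms: osmium tetroxide, O=[Os](=O)(=O)=O; sodium periodate, [Na+].[O-]I(=O)(=O)=O
Why: Lemieux–Johnson cleavage (osmylation, then periodate glycol fission) turns the vinyl group into aldehyde 20 without touching C3, NaBH4 reduces the aldehyde but not the methyl ester, and the benzyl ethers shield both guaiacol rings from periodate.

Step 11
Reactants: 21 dibenzyl ether of the target
Product: 22 methyl (1R,2S,3S)-7-hydroxy-1-(4-hydroxy-3-methoxyphenyl)-3-(hydroxymethyl)-6-methoxy-1,2,3,4-tetrahydronaphthalene-2-carboxylate (CNP0241585.1)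
Conditions: H2 (1 atm), Pd/C, EtOAc/MeOH, rt
Reagents that add atoms: none
Why: hydrogenolysis cleaves both aryl benzyl ethers while the doubly benzylic C1–H bond, the ester and the primary alcohol are inert.

**Compound list**

1 | 2-bromo-5-hydroxy-4-methoxybenzaldehyde | O=Cc1cc(O)c(OC)cc1Br | starting material
2 | 5-(benzyloxy)-2-bromo-4-methoxybenzaldehyde | O=Cc1cc(OCc2ccccc2)c(OC)cc1Br | intermediate
3 | allyltributylstannane | C=CC[Sn](CCCC)(CCCC)CCCC | starting material
4 | 2-allyl-5-(benzyloxy)-4-methoxybenzaldehyde | O=Cc1cc(OCc2ccccc2)c(OC)cc1CC=C | intermediate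
5 | 4-bromo-2-methoxyphenol | COc1cc(Br)ccc1O | starting material
6 | (4-bromo-2-methoxyphenoxy)triisopropylsilane | COc1cc(Br)ccc1O[Si](C(C)C)(C(C)C)C(C)C | intermediate
7 | [3-methoxy-4-(triisopropylsilyloxy)phenyl]lithium | [Li]c1ccc(O[Si](C(C)C)(C(C)C)C(C)C)c(OC)c1 | intermediate (not isolated)
8 | lithium [2-allyl-5-(benzyloxy)-4-methoxyphenyl][3-methoxy-4-(triisopropylsilyloxy)phenyl]methanolate, racemic | [Li]OC(c1cc(OCc2ccccc2)c(OC)cc1CC=C)c1ccc(O[Si](C(C)C)(C(C)C)C(C)C)c(OC)c1 | intermediate (not isolated)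
9 | [2-allyl-5-(benzyloxy)-4-methoxyphenyl][3-methoxy-4-(triisopropylsilyloxy)phenyl]methyl pivalate, racemic | C=CCc1cc(OC)c(OCc2ccccc2)cc1C(OC(=O)C(C)(C)C)c1ccc(O[Si](C(C)C)(C(C)C)C(C)C)c(OC)c1 | intermediate
10 | allyl methyl carbonate | C=CCOC(=O)OC | starting material
11 | (E)-4-{4-(benzyloxy)-5-methoxy-2-[(pivaloyloxy)(3-methoxy-4-(triisopropylsilyloxy)phenyl)methyl]phenyl}but-2-en-1-yl methyl carbonate, racemic | COC(=O)OC/C=C/Cc1cc(OC)c(OCc2ccccc2)cc1C(OC(=O)C(C)(C)C)c1ccc(O[Si](C(C)C)(C(C)C)C(C)C)c(OC)c1 | intermediate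
12 | dimethyl malonate | COC(=O)CC(=O)OC | starting material
13 | dimethyl 2-[(2R)-1-{4-(benzyloxy)-5-methoxy-2-[(pivaloyloxy)(3-methoxy-4-(triisopropylsilyloxy)phenyl)methyl]phenyl}but-3-en-2-yl]malonate, both epimers at the pivalate carbon | COC(=O)C(C(=O)OC)[C@@H](C=C)Cc1cc(OC)c(OCc2ccccc2)cc1C(OC(=O)C(C)(C)C)c1ccc(O[Si](C(C)C)(C(C)C)C(C)C)c(OC)c1 | intermediate
14 | tetrabutylammonium phenoxide of desilylated 13 | COC(=O)C(C(=O)OC)[C@@H](C=C)Cc1cc(OC)c(OCc2ccccc2)cc1C(OC(=O)C(C)(C)C)c1ccc([O-])c(OC)c1.CCCC[N+](CCCC)(CCCC)CCCC | intermediate (not isolated)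
15 | para-quinone methide: dimethyl 2-[(2R)-1-{4-(benzyloxy)-5-methoxy-2-[(3-methoxy-4-oxocyclohexa-2,5-dien-1-ylidene)methyl]phenyl}but-3-en-2-yl]malonate | COC(=O)C(C(=O)OC)[C@@H](C=C)Cc1cc(OC)c(OCc2ccccc2)cc1C=C1C=CC(=O)C(OC)=C1 | intermediate (not isolated)
16 | tetrabutylammonium phenoxide of dimethyl (1R,3R)-7-(benzyloxy)-1-(4-hydroxy-3-methoxyphenyl)-6-methoxy-3-vinyl-3,4-dihydronaphthalene-2,2(1H)-dicarboxylate (aryl cis to vinyl) | COC(=O)C1(C(=O)OC)[C@@H](C=C)Cc2cc(OC)c(OCc3ccccc3)cc2[C@H]1c1ccc([O-])c(OC)c1.CCCC[N+](CCCC)(CCCC)CCCC | intermediate (not isolated)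
17 | dimethyl (1R,3R)-7-(benzyloxy)-1-[4-(benzyloxy)-3-methoxyphenyl]-6-methoxy-3-vinyl-3,4-dihydronaphthalene-2,2(1H)-dicarboxylate (aryl cis to vinyl) | COC(=O)C1(C(=O)OC)[C@@H](C=C)Cc2cc(OC)c(OCc3ccccc3)cc2[C@H]1c1ccc(OCc2ccccc2)c(OC)c1 | intermediate
18 | methyl (1R,3R)-7-(benzyloxy)-1-[4-(benzyloxy)-3-methoxyphenyl]-6-methoxy-3-vinyl-1,2,3,4-tetrahydronaphthalene-2-carboxylate, C2 epimers | COC(=O)C1[C@@H](C=C)Cc2cc(OC)c(OCc3ccccc3)cc2[C@H]1c1ccc(OCc2ccccc2)c(OC)c1 | intermediate
19 | methyl (1R,2R,3R)-7-(benzyloxy)-1-[4-(benzyloxy)-3-methoxyphenyl]-6-methoxy-3-vinyl-1,2,3,4-tetrahydronaphthalene-2-carboxylate (1,2-trans, 2,3-trans) | COC(=O)[C@@H]1[C@@H](C=C)Cc2cc(OC)c(OCc3ccccc3)cc2[C@H]1c1ccc(OCc2ccccc2)c(OC)c1 | intermediate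
20 | methyl (1R,2S,3S)-7-(benzyloxy)-1-[4-(benzyloxy)-3-methoxyphenyl]-3-formyl-6-methoxy-1,2,3,4-tetrahydronaphthalene-2-carboxylate | COC(=O)[C@@H]1[C@@H](C=O)Cc2cc(OC)c(OCc3ccccc3)cc2[C@H]1c1ccc(OCc2ccccc2)c(OC)c1 | intermediate (not isolated)
21 | methyl (1R,2S,3S)-7-(benzyloxy)-1-[4-(benzyloxy)-3-methoxyphenyl]-3-(hydroxymethyl)-6-methoxy-1,2,3,4-tetrahydronaphthalene-2-carboxylate | COC(=O)[C@@H]1[C@@H](CO)Cc2cc(OC)c(OCc3ccccc3)cc2[C@H]1c1ccc(OCc2ccccc2)c(OC)c1 | intermediate
22 | methyl (1R,2S,3S)-7-hydroxy-1-(4-hydroxy-3-methoxyphenyl)-3-(hydroxymethyl)-6-methoxy-1,2,3,4-tetrahydronaphthalene-2-carboxylate | COC(=O)[C@@H]1[C@@H](CO)Cc2cc(OC)c(O)cc2[C@H]1c1ccc(O)c(OC)c1 | target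

**Step count**

Total: 11 steps. Longest linear sequence: 10 steps (1, 2, 4, 5, 6, 7, 8, 9, 10, 11); step 3 prepares the ring C bromide.

**Steps most likely to fail**

1. Step 7, facial selectivity at C1. With two esters on C2 there is no 1,2-bias, and the pseudo-equatorial aryl is flanked by an ester and H8. Attack on the other face of the quinone methide, or partial retro-addition before the phenoxide is capped, could give the aryl trans to the vinyl group.

   The fallback turns that preference to use by anchoring on C1 and inverting C3 later. It sets out from 11 and 12. Step 6 is run with the mirror-image (Ra,R,R) ligand to give dimethyl 2-[(2S)-1-{4-(benzyloxy)-5-methoxy-2-[(pivaloyloxy)(3-methoxy-4-(triisopropylsilyloxy)phenyl)methyl]phenyl}but-3-en-2-yl]malonate F1. Bu4NF in THF at room temperature, with the phenoxide left to open and re-close by retro-1,6-addition before BnBr is added, should then collect the isomer with the C1 aryl pseudo-axial and trans to the equatorial vinyl group. This is dimethyl (1R,3S)-7-(benzyloxy)-1-[4-(benzyloxy)-3-methoxyphenyl]-6-methoxy-3-vinyl-3,4-dihydronaphthalene-2,2(1H)-dicarboxylate F2, which has the same C1 configuration as 17. LiCl in wet DMSO gives methyl (1R,3S)-7-(benzyloxy)-1-[4-(benzyloxy)-3-methoxyphenyl]-6-methoxy-3-vinyl-1,2,3,4-tetrahydronaphthalene-2-carboxylate F3. OsO4/NaIO4 gives the 3-epimeric aldehyde, methyl (1R,3R)-7-(benzyloxy)-1-[4-(benzyloxy)-3-methoxyphenyl]-3-formyl-6-methoxy-1,2,3,4-tetrahydronaphthalene-2-carboxylate F4. DBU in CH2Cl2 then epimerises the two enolisable centres C2 and C3 to the all-equatorial aldehyde 20, where the route is rejoined and NaBH4 gives 21.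

2. Step 6, premature loss of the aryl silyl ether or the pivalate under the methoxide and guanidine base. This would release the quinone methide in the allylation flask; erosion of the branched-to-linear ratio would also be felt here.

   The fallback moves the allylic alkylation ahead of ring C. It sets out from 4. Trimethyl orthoformate with catalytic TsOH gives 1-allyl-4-(benzyloxy)-2-(dimethoxymethyl)-5-methoxybenzene F5. Cross-metathesis with 10 as in step 5 gives (E)-4-[4-(benzyloxy)-2-(dimethoxymethyl)-5-methoxyphenyl]but-2-en-1-yl methyl carbonate F6. The conditions of step 6 with 12 give dimethyl 2-{(2R)-1-[4-(benzyloxy)-2-(dimethoxymethyl)-5-methoxyphenyl]but-3-en-2-yl}malonate F7. TsOH in wet acetone frees dimethyl 2-{(2R)-1-[4-(benzyloxy)-2-formyl-5-methoxyphenyl]but-3-en-2-yl}malonate F8. Bromide 6 is converted (n-BuLi, B(OiPr)3, dilute acid) into [3-methoxy-4-(triisopropylsilyloxy)phenyl]boronic acid F9. This is added to F8 by base-free rhodium-catalysed 1,2-addition (Rh(acac)(CO)2, dppf, DME/H2O, 80 °C), which tolerates the acidic malonate, to give dimethyl 2-[(2R)-1-{4-(benzyloxy)-2-[hydroxy(3-methoxy-4-(triisopropylsilyloxy)phenyl)methyl]-5-methoxyphenyl}but-3-en-2-yl]malonate F10. PivCl, pyridine and DMAP convert F10 into 13, where the route is rejoined.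

3. Step 8, sluggish demethylation at the congested quaternary diester, with thermal degradation (double-bond migration, ether cleavage) at 150 °C.

   The fallback uses a malonate with one ester removable at room temperature. It sets out from 11. Commercial allyl methyl malonate (C=CCOC(=O)CC(=O)OC) under the conditions of step 6 gives 1-allyl 3-methyl 2-[(2R)-1-{4-(benzyloxy)-5-methoxy-2-[(pivaloyloxy)(3-methoxy-4-(triisopropylsilyloxy)phenyl)methyl]phenyl}but-3-en-2-yl]malonate F11. The conditions of step 7 close ring B to 2-allyl 2-methyl (1R,3R)-7-(benzyloxy)-1-[4-(benzyloxy)-3-methoxyphenyl]-6-methoxy-3-vinyl-3,4-dihydronaphthalene-2,2(1H)-dicarboxylate F12. Pd(PPh3)4 and morpholine in THF remove the allyl ester (Tsuji–Trost deallylation) to give (1R,3R)-7-(benzyloxy)-1-[4-(benzyloxy)-3-methoxyphenyl]-6-methoxy-2-(methoxycarbonyl)-3-vinyl-1,2,3,4-tetrahydronaphthalene-2-carboxylic acid F13. Warming F13 in toluene at 90 °C decarboxylates it to 18, where the route is rejoined.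

**Further compounds**

F1 | step 7 | dimethyl 2-[(2S)-1-{4-(benzyloxy)-5-methoxy-2-[(pivaloyloxy)(3-methoxy-4-(triisopropylsilyloxy)phenyl)methyl]phenyl}but-3-en-2-yl]malonate | COC(=O)C(C(=O)OC)[C@H](C=C)Cc1cc(OC)c(OCc2ccccc2)cc1C(OC(=O)C(C)(C)C)c1ccc(O[Si](C(C)C)(C(C)C)C(C)C)c(OC)c1
F2 | step 7 | dimethyl (1R,3S)-7-(benzyloxy)-1-[4-(benzyloxy)-3-methoxyphenyl]-6-methoxy-3-vinyl-3,4-dihydronaphthalene-2,2(1H)-dicarboxylate | COC(=O)C1(C(=O)OC)[C@H](C=C)Cc2cc(OC)c(OCc3ccccc3)cc2[C@H]1c1ccc(OCc2ccccc2)c(OC)c1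
F3 | step 7 | methyl (1R,3S)-7-(benzyloxy)-1-[4-(benzyloxy)-3-methoxyphenyl]-6-methoxy-3-vinyl-1,2,3,4-tetrahydronaphthalene-2-carboxylate, C2 epimers | COC(=O)C1[C@H](C=C)Cc2cc(OC)c(OCc3ccccc3)cc2[C@H]1c1ccc(OCc2ccccc2)c(OC)c1
F4 | step 7 | methyl (1R,3R)-7-(benzyloxy)-1-[4-(benzyloxy)-3-methoxyphenyl]-3-formyl-6-methoxy-1,2,3,4-tetrahydronaphthalene-2-carboxylate, C2 epimers | COC(=O)C1[C@H](C=O)Cc2cc(OC)c(OCc3ccccc3)cc2[C@H]1c1ccc(OCc2ccccc2)c(OC)c1
F5 | step 6 | 1-allyl-4-(benzyloxy)-2-(dimethoxymethyl)-5-methoxybenzene | COC(OC)c1cc(OCc2ccccc2)c(OC)cc1CC=C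
F6 | step 6 | (E)-4-[4-(benzyloxy)-2-(dimethoxymethyl)-5-methoxyphenyl]but-2-en-1-yl methyl carbonate | COC(=O)OC/C=C/Cc1cc(OC)c(OCc2ccccc2)cc1C(OC)OC
F7 | step 6 | dimethyl 2-{(2R)-1-[4-(benzyloxy)-2-(dimethoxymethyl)-5-methoxyphenyl]but-3-en-2-yl}malonate | COC(=O)C(C(=O)OC)[C@@H](C=C)Cc1cc(OC)c(OCc2ccccc2)cc1C(OC)OC
F8 | step 6 | dimethyl 2-{(2R)-1-[4-(benzyloxy)-2-formyl-5-methoxyphenyl]but-3-en-2-yl}malonate | COC(=O)C(C(=O)OC)[C@@H](C=C)Cc1cc(OC)c(OCc2ccccc2)cc1C=O
F9 | step 6 | [3-methoxy-4-(triisopropylsilyloxy)phenyl]boronic acid | COc1cc(B(O)O)ccc1O[Si](C(C)C)(C(C)C)C(C)C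
F10 | step 6 | dimethyl 2-[(2R)-1-{4-(benzyloxy)-2-[hydroxy(3-methoxy-4-(triisopropylsilyloxy)phenyl)methyl]-5-methoxyphenyl}but-3-en-2-yl]malonate, carbinol epimers | COC(=O)C(C(=O)OC)[C@@H](C=C)Cc1cc(OC)c(OCc2ccccc2)cc1C(O)c1ccc(O[Si](C(C)C)(C(C)C)C(C)C)c(OC)c1
F11 | step 8 | 1-allyl 3-methyl 2-[(2R)-1-{4-(benzyloxy)-5-methoxy-2-[(pivaloyloxy)(3-methoxy-4-(triisopropylsilyloxy)phenyl)methyl]phenyl}but-3-en-2-yl]malonate, epimer mixture | C=CCOC(=O)C(C(=O)OC)[C@@H](C=C)Cc1cc(OC)c(OCc2ccccc2)cc1C(OC(=O)C(C)(C)C)c1ccc(O[Si](C(C)C)(C(C)C)C(C)C)c(OC)c1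
F12 | step 8 | 2-allyl 2-methyl (1R,3R)-7-(benzyloxy)-1-[4-(benzyloxy)-3-methoxyphenyl]-6-methoxy-3-vinyl-3,4-dihydronaphthalene-2,2(1H)-dicarboxylate, C2 epimers | C=CCOC(=O)C1(C(=O)OC)[C@@H](C=C)Cc2cc(OC)c(OCc3ccccc3)cc2[C@H]1c1ccc(OCc2ccccc2)c(OC)c1
F13 | step 8 | (1R,3R)-7-(benzyloxy)-1-[4-(benzyloxy)-3-methoxyphenyl]-6-methoxy-2-(methoxycarbonyl)-3-vinyl-1,2,3,4-tetrahydronaphthalene-2-carboxylic acid, C2 epimers | OC(=O)C1(C(=O)OC)[C@@H](C=C)Cc2cc(OC)c(OCc3ccccc3)cc2[C@H]1c1ccc(OCc2ccccc2)c(OC)c1
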